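**Retrosynthetic overview**

1. Target 42 comes from nona-ether 41 by cleavage of all aryl alkyl ethers. Furan ring 2 (O1'–C2'–C3', trans) is closed by a catalyst-controlled carbene C–H insertion into the OCH2 of a 2,4-dimethoxybenzyl ether on the central phenol, after ortho-formylation at C5 and conversion into a diaryl ketone hydrazone.
2. The strategy rests on ring B, the 3,5-dioxygenated benzene ring. Its adjacent carbons Cb1 (bonded to C3 of furan ring 1) and Cb6 (bonded to the aryl-bearing methine Cα) are the only link between these two benzylic methines in the seven-membered ring (C3–Cb1–Cb6–Cα–CH2–C4–C3a). Cutting Cb1–Cb6, Cb2–Cb3 and Cb4–Cb5 gives diyne 26 (C3 ethynyl plus side-chain silyl ynol ether) and ethoxyacetylene 27, so one (2+2+2) event closes ring B and the seven-membered ring and places the two ynol oxygens meta.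
3. Diyne 26 comes from benzylic bromide 13 by Evans alkylation (sets Cα), then acyl → alkyne → silyl ynol ether. The C3 ethynyl group is carried as a 1,1-dibromoalkene so that the two alkynes stay distinct.
4. Furan ring 1 comes from enantioselective carbene C–H insertion of aryl diazoacetate 7 into one of two identical 4-methoxybenzyl ethers (the other protects the central phenol), then epimerisation to trans. The arene is 3,5-dihydroxybenzyl alcohol.
5. Ring order: central benzene ring (bought) → furan ring 1 → ring B together with the seven-membered ring → furan ring 2.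

Key step: step 18

Assumption: the sense of asymmetric induction of the chiral dirhodium catalyst of step 6 is taken as written; if the substrate gives the antipodal ring, the enantiomeric catalyst is used and nothing else changes. Step 26 uses a second chiral dirhodium catalyst, Rh2(PTAD)4, whose handedness is chosen to deliver 3'S.

Locants: furan ring 1 = O1, C2, C3 fused at C3a/C7a to the central ring (C4 carries the seven-ring CH2, C5 is the free position, C6 the oxygen used for furan ring 2, C7 lies between the two oxygens). Ring B = Cb1 (on C3), Cb2 (H), Cb3 (O), Cb4 (H), Cb5 (O), Cb6 (on Cα). Cα = aryl-bearing methine of the seven-membered ring. Furan ring 2 = O1', C2', C3'. PMB = 4-methoxybenzyl, DMB = 2,4-dimethoxybenzyl.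

**Route**

Step 1
Reactants: 1 3,5-dihydroxybenzyl alcohol; 2 4-methoxybenzyl chloride (2.2 equiv in all)
Product: 3 [3,5-bis(4-methoxybenzyloxy)phenyl]methanol
Conditions: K2CO3, KI (cat.), DMF, 60 °C
Reagents that add atoms: 4-methoxybenzyl chloride, the second equivalent of 2 (COc1ccc(CCl)cc1)
Why: Twofold Williamson etherification of the two phenoxides, each taking one molecule of the benzylic chloride, leaves the un-ionised benzylic alcohol free and keeps the ring symmetric; one PMB ether later supplies C2 and its aryl group of furan ring 1, the other protects the central phenol.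

Step 2
Reactants: 3 [3,5-bis(4-methoxybenzyloxy)phenyl]methanol
Product: 4 tert-butyl{[3,5-bis(4-methoxybenzyloxy)benzyl]oxy}dimethylsilane
Conditions: t-BuMe2SiCl, imidazole, DMF, rt
Reagents that add atoms: tert-butyldimethylsilyl chloride (CC(C)(C)[Si](C)(C)Cl)
Why: Standard silylation of the primary alcohol; the bulky silyl ether is a poor partner for carbene ylide formation in step 6.

Step 3
Reactants: 4 tert-butyl{[3,5-bis(4-methoxybenzyloxy)benzyl]oxy}dimethylsilane
Product: 5 {[2-bromo-3,5-bis(4-methoxybenzyloxy)benzyl]oxy}(tert-butyl)dimethylsilane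
Conditions: NBS (1.0 equiv), MeCN, 0 °C, dark
Reagents that add atoms: N-bromosuccinimide (O=C1CCC(=O)N1Br)
Why: Electrophilic aromatic bromination should go to C2 (ortho to one alkoxy group, para to the other; equivalent to C6) and not to the hindered position between the two ethers, as with other 3,5-dialkoxybenzyl derivatives; the anisyl rings are much less activated.

Step 4
Reactants: 5 {[2-bromo-3,5-bis(4-methoxybenzyloxy)benzyl]oxy}(tert-butyl)dimethylsilane
Product: 6 methyl 2-[2-(tert-butyldimethylsilyloxymethyl)-4,6-bis(4-methoxybenzyloxy)phenyl]acetate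
Conditions: BrZnCH2CO2Me (from BrCH2CO2Me and Zn, THF), Pd2(dba)3 (2.5 mol %), XPhos (10 mol %), THF, 65 °C
Reagents that add atoms: methyl bromoacetate, used as its zinc reagent (COC(=O)CBr)
Why: Negishi-type coupling of the aryl bromide with a Reformatsky reagent; zerovalent palladium with a bulky biarylphosphine handles the doubly ortho-substituted electron-rich bromide, and the zinc enolate is too weakly basic to disturb the ethers.

Step 5
Reactants: 6 methyl 2-[2-(tert-butyldimethylsilyloxymethyl)-4,6-bis(4-methoxybenzyloxy)phenyl]acetate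
Product: 7 methyl 2-diazo-2-[2-(tert-butyldimethylsilyloxymethyl)-4,6-bis(4-methoxybenzyloxy)phenyl]acetate
Conditions: 4-acetamidobenzenesulfonyl azide, DBU, MeCN, 0 °C to rt
Reagents that add atoms: 4-acetamidobenzenesulfonyl azide (CC(=O)Nc1ccc(cc1)S(=O)(=O)N=[N+]=[N-])
Why: Regitz diazo transfer to the arylacetate enolate formed with DBU.

Step 6
Reactants: 7 methyl 2-diazo-2-[2-(tert-butyldimethylsilyloxymethyl)-4,6-bis(4-methoxybenzyloxy)phenyl]acetate
Product: 9 methyl (2R,3R)-4-(tert-butyldimethylsilyloxymethyl)-6-(4-methoxybenzyloxy)-2-(4-methoxyphenyl)-2,3-dihydrobenzofuran-3-carboxylate (trans ester), via cis ester 8 (not isolated)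
Conditions: Rh2(S-PTTL)4 (1 mol %), toluene, −60 °C; then NaOMe, MeOH, rt
Reagents that add atoms: none
Why: Enantioselective intramolecular 1,5 C–H insertion of the dirhodium carbene into the activated OCH2Ar bond of the ortho PMB ether (the only C–H bond that gives a five-membered ring) closes furan ring 1 as the cis ester with C2 set as R by the chiral carboxylate ligands, and methoxide then epimerises the acidic C3 to the more stable trans ester (3R) without touching C2.

Step 7
Reactants: 9 methyl (2R,3R)-4-(tert-butyldimethylsilyloxymethyl)-6-(4-methoxybenzyloxy)-2-(4-methoxyphenyl)-2,3-dihydrobenzofuran-3-carboxylate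
Product: 10 (2R,3R)-4-(tert-butyldimethylsilyloxymethyl)-6-(4-methoxybenzyloxy)-2-(4-methoxyphenyl)-2,3-dihydrobenzofuran-3-carbaldehyde
Conditions: i-Bu2AlH (1.1 equiv), CH2Cl2, −78 °C; Rochelle salt work-up
Reagents that add atoms: none
Why: Partial reduction of the ester through the tetrahedral aluminium hemiacetal that is stable at −78 °C; C3 is epimerisable in the aldehyde, but trans is the thermodynamic isomer.

Step 8
Reactants: 10 (2R,3R)-4-(tert-butyldimethylsilyloxymethyl)-6-(4-methoxybenzyloxy)-2-(4-methoxyphenyl)-2,3-dihydrobenzofuran-3-carbaldehyde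
Product: 11 (2R,3R)-4-(tert-butyldimethylsilyloxymethyl)-3-(2,2-dibromovinyl)-6-(4-methoxybenzyloxy)-2-(4-methoxyphenyl)-2,3-dihydrobenzofuran
Conditions: CBr4, PPh3, Et3N, CH2Cl2, 0 °C
Reagents that add atoms: carbon tetrabromide (BrC(Br)(Br)Br)
Why: Ramirez dibromo-olefination (first stage of the Corey–Fuchs sequence) gives a base-stable latent form of the C3 ethynyl group, so that the two alkynes of the later diyne can be made one after the other.

Step 9
Reactants: 11 (2R,3R)-4-(tert-butyldimethylsilyloxymethyl)-3-(2,2-dibromovinyl)-6-(4-methoxybenzyloxy)-2-(4-methoxyphenyl)-2,3-dihydrobenzofuran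
Product: 12 [(2R,3R)-3-(2,2-dibromovinyl)-6-(4-methoxybenzyloxy)-2-(4-methoxyphenyl)-2,3-dihydrobenzofuran-4-yl]methanol
Conditions: Bu4NF, AcOH, THF, 0 °C
Reagents that add atoms: none
Why: Fluoride cleavage of the primary silyl ether, buffered with acetic acid so that the dibromoalkene is not dehydrobrominated.

Step 10
Reactants: 12 [(2R,3R)-3-(2,2-dibromovinyl)-6-(4-methoxybenzyloxy)-2-(4-methoxyphenyl)-2,3-dihydrobenzofuran-4-yl]methanol
Product: 13 (2R,3R)-4-(bromomethyl)-3-(2,2-dibromovinyl)-6-(4-methoxybenzyloxy)-2-(4-methoxyphenyl)-2,3-dihydrobenzofuran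
Conditions: CBr4, PPh3, CH2Cl2, 0 °C
Reagents that add atoms: carbon tetrabromide (BrC(Br)(Br)Br)
Why: Appel bromination of the benzylic alcohol under neutral conditions; the bromide sits meta to both ring oxygens and should be stable enough to handle.

Step 11
Reactants: 14 (R)-4-benzyl-2-oxazolidinone; 15 (2,4-dimethoxyphenyl)acetic acid
Product: 17 (R)-4-benzyl-3-[(2,4-dimethoxyphenyl)acetyl]oxazolidin-2-one, via mixed pivalic anhydride 16 (not isolated)
Conditions: t-BuCOCl, Et3N, THF, −20 °C; then 14, LiCl, rt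
Reagents that add atoms: none
Why: N-acylation of the oxazolidinone through the mixed anhydride (LiCl/Et3N activation); pivaloyl chloride only activates the acid.

Step 12
Reactants: 13 (2R,3R)-4-(bromomethyl)-3-(2,2-dibromovinyl)-6-(4-methoxybenzyloxy)-2-(4-methoxyphenyl)-2,3-dihydrobenzofuran; 17 (R)-4-benzyl-3-[(2,4-dimethoxyphenyl)acetyl]oxazolidin-2-one
Product: 18 (R)-4-benzyl-3-[(2R)-3-[(2R,3R)-3-(2,2-dibromovinyl)-6-(4-methoxybenzyloxy)-2-(4-methoxyphenyl)-2,3-dihydrobenzofuran-4-yl]-2-(2,4-dimethoxyphenyl)propanoyl]oxazolidin-2-one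
Conditions: NaN(SiMe3)2, THF, −78 °C; then 13, −78 to −20 °C
Reagents that add atoms: none
Why: Evans alkylation: the chelated Z sodium enolate is benzylated on the face opposite to the benzyl group of the (R)-auxiliary, which sets the side-chain stereocentre as R, the configuration that becomes Cα.

Step 13
Reactants: 18 alkylated imide
Product: 19 (2R)-3-[(2R,3R)-3-(2,2-dibromovinyl)-6-(4-methoxybenzyloxy)-2-(4-methoxyphenyl)-2,3-dihydrobenzofuran-4-yl]-2-(2,4-dimethoxyphenyl)propan-1-ol
Conditions: LiBH4, MeOH (1 equiv), THF, 0 °C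
Reagents that add atoms: none
Why: Reductive removal of the auxiliary (hydride attacks the exocyclic imide carbonyl) without touching the new stereocentre or the dibromoalkene.

Step 14
Reactants: 19 side-chain primary alcohol
Product: 20 (2R)-3-[(2R,3R)-3-(2,2-dibromovinyl)-6-(4-methoxybenzyloxy)-2-(4-methoxyphenyl)-2,3-dihydrobenzofuran-4-yl]-2-(2,4-dimethoxyphenyl)propanal
Conditions: Dess–Martin periodinane, NaHCO3, CH2Cl2, 0 °C; used at once
Reagents that add atoms: none
Why: Dess–Martin oxidation under buffered conditions, which should not enolise the α-aryl aldehyde.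

Step 15
Reactants: 20 side-chain aldehyde
Product: 21 (2R,3R)-3-(2,2-dibromovinyl)-4-[(2S)-2-(2,4-dimethoxyphenyl)but-3-yn-1-yl]-6-(4-methoxybenzyloxy)-2-(4-methoxyphenyl)-2,3-dihydrobenzofuran
Conditions: (MeO)2P(O)CHN2, KOt-Bu (anion preformed), THF, −78 °C to rt
Reagents that add atoms: dimethyl (diazomethyl)phosphonate (COP(=O)(OC)C=[N+]=[N-])
Why: Seyferth–Gilbert homologation (phosphonate anion adds to the aldehyde; loss of phosphate and N2 gives an alkylidene carbene that rearranges by 1,2-H shift); it is run at −78 °C without alkyllithium, so the dibromoalkene survives and the stereocentre is kept (its label becomes S only through the priority change).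

Step 16
Reactants: 21 side-chain terminal alkyne
Product: 24 (2R,3R)-3-(2,2-dibromovinyl)-4-[(2S)-2-(2,4-dimethoxyphenyl)-4-(triisopropylsilyloxy)but-3-yn-1-yl]-6-(4-methoxybenzyloxy)-2-(4-methoxyphenyl)-2,3-dihydrobenzofuran, via lithium acetylide 22 (not isolated), via lithium ynolate 23 (not isolated)
Conditions: LiN(SiMe3)2 (1.0 equiv), THF, −78 °C; LiOOt-Bu (from t-BuOOH and LiN(SiMe3)2), −78 to 0 °C; i-Pr3SiOTf, −78 °C
Reagents that add atoms: tert-butyl hydroperoxide, used as its lithium salt (CC(C)(C)OO); triisopropylsilyl trifluoromethanesulfonate (CC(C)[Si](C(C)C)(C(C)C)OS(=O)(=O)C(F)(F)F)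
Why: Oxygenation of the lithium acetylide by lithium tert-butyl peroxide gives the lithium ynolate, which the bulky silyl triflate traps on oxygen; only one equivalent of amide base is used so that the dibromoalkene is not attacked.

Step 17
Reactants: 24 silyl ynol ether with C3 dibromoalkene
Product: 26 (2R,3R)-3-ethynyl-4-[(2S)-2-(2,4-dimethoxyphenyl)-4-(triisopropylsilyloxy)but-3-yn-1-yl]-6-(4-methoxybenzyloxy)-2-(4-methoxyphenyl)-2,3-dihydrobenzofuran, via C3 lithium acetylide 25 (not isolated)
Conditions: n-BuLi (2.1 equiv), THF, −78 °C; then H2O (pH 7 buffer)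
Reagents that add atoms: none
Why: Second stage of the Corey–Fuchs sequence (bromine–lithium exchange, Fritsch–Buttenberg–Wiechell rearrangement, deprotonation, then protonation on work-up); at −78 °C the exchange should be far faster than attack of n-BuLi at the hindered silicon of the ynol ether.

Step 18
Reactants: 26 diyne (C3 ethynyl and side-chain silyl ynol ether); 27 ethoxyacetylene
Product: 28 tetracyclic ring-B silyl ether: (2R,3R,αR) core of furan ring 1 + central ring + seven-membered ring + ring B, with Cb3-OEt, Cb5-OSi(i-Pr)3, C6-OPMB, 2-(4-methoxyphenyl) and Cα-(2,4-dimethoxyphenyl)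
Conditions: [Rh(cod)2]BF4 (10 mol %), rac-BINAP (10 mol %), pre-treated with H2, CH2Cl2, rt, slow addition of 26 and 27 (5 equiv)
Reagents that add atoms: none
Why: The cationic monovalent-rhodium bisphosphine complex binds the C3 ethynyl group and the silyl ynol ether of 26 and couples them oxidatively to a rhodacyclopentadiene; this forms Cb1–Cb6 and closes the seven-membered ring (exo closure at both alkynes, the five-atom tether being held folded by the peri relation of C3 and C4 on the rigid benzofuran). Insertion of 27 and reductive elimination then form Cb2–Cb3 and Cb4–Cb5 and close ring B as a benzene ring. The closest known reaction type is the cationic rhodium–BINAP [2+2+2] cyclotrimerisation of tethered diynes with terminal and heteroatom-substituted monoalkynes, used here with a 1,8-diyne. No stereocentre is formed; C2, C3 and Cα lie outside the reacting π systems and keep their configuration, so the racemic ligand suffices. The step needs regioselective insertion of 27 (its OEt carbon bonding to the CH terminus Cb2, so that OEt and OSi end up meta) and cross- over homo-trimerisation. The first should be secured by steric repulsion between OEt and the siloxy-bearing terminus Cb5 and by the matched polarity of the two ynol ethers (nucleophilic CH of 27 joining the oxygen-bearing Cb5), the second by slow addition so that intramolecular coupling of 26 precedes uptake of 27.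

Step 19
Reactants: 28 tetracyclic ring-B silyl ether
Product: 30 tetracyclic ring-B methyl ether (2R,3R,αR; Cb3-OEt, Cb5-OMe, C6-OPMB), via ring-B phenoxide 29 (not isolated)
Conditions: Bu4NF, MeI, THF, 0 °C to rt
Reagents that add atoms: iodomethane (CI)
Why: Fluoride cleaves the hindered aryl silyl ether and the naked phenoxide is O-methylated in the same flask (Williamson), so that ring B carries only alkyl ethers and the central phenol will be the only free one.

Step 20
Reactants: 30 tetracyclic ring-B methyl ether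
Product: 31 tetracyclic central phenol (2R,3R,αR; C6-OH)
Conditions: H2 (1 atm), Pd/C, EtOAc, rt
Reagents that add atoms: none
Why: Hydrogenolysis of the primary benzylic aryl ether on palladium, which should be faster than cleavage of the secondary, ring-bound benzylic C2–O bond of furan ring 1.

Step 21
Reactants: 31 tetracyclic central phenol
Product: 32 tetracyclic salicylaldehyde (2R,3R,αR; C6-OH, C5-CHO)
Conditions: MgCl2, Et3N, (CH2O)n, MeCN, reflux
Reagents that add atoms: paraformaldehyde, as formaldehyde (C=O)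
Why: Magnesium-phenoxide-directed ortho-formylation (hydroxymethylation, then Oppenauer-type hydride transfer to a second formaldehyde) acts only on the ring with the free phenol and should go to C5 (ortho to OH, para to O1) in preference to C7 between the two oxygens, as with orcinol-type phenols.

Step 22
Reactants: 32 tetracyclic salicylaldehyde; 33 2,4-dimethoxybenzyl alcohol
Product: 34 tetracyclic DMB ether aldehyde (2R,3R,αR; C6-ODMB, C5-CHO)
Conditions: PPh3, DIAD, THF, 0 °C to rt
Reagents that add atoms: none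
Why: Mitsunobu etherification of the acidic salicylaldehyde phenol with the primary benzylic alcohol; this benzyl group will deliver C2' and its aryl group.

Step 23
Reactants: 34 tetracyclic DMB ether aldehyde; 35 3,5-dimethoxyphenylmagnesium bromide
Product: 36 tetracyclic diaryl carbinol (2R,3R,αR; C5-CH(OH)(3,5-dimethoxyphenyl), both carbinol epimers)
Conditions: THF, 0 °C; then H2O
Reagents that add atoms: none
Why: Grignard addition to the aldehyde; the carbinol centre forms as a mixture that is removed in the next step.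

Step 24
Reactants: 36 tetracyclic diaryl carbinol
Product: 37 tetracyclic diaryl ketone (2R,3R,αR; C5-CO(3,5-dimethoxyphenyl), C6-ODMB)
Conditions: Dess–Martin periodinane, NaHCO3, CH2Cl2, rt
Reagents that add atoms: none
Why: Dess–Martin oxidation of the doubly benzylic alcohol to the ketone.

Step 25
Reactants: 37 tetracyclic diaryl ketone
Product: 38 tetracyclic diaryl ketone hydrazone (2R,3R,αR; E/Z mixture)
Conditions: N2H4·H2O, AcOH (cat.), EtOH, 90 °C, sealed tube
Reagents that add atoms: hydrazine hydrate (NN)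
Why: Acid-catalysed condensation of the ketone with hydrazine (hydrazone formation), forced by heat because the ketone is doubly ortho-substituted.

Step 26
Reactants: 38 tetracyclic diaryl ketone hydrazone
Product: 40 cis nona-ether (2R,3R,αR,2'R,3'S): furan ring 2 closed with 2'-(2,4-dimethoxyphenyl) and 3'-(3,5-dimethoxyphenyl) cis, via diaryldiazomethane 39 (not isolated)
Conditions: MnO2, CH2Cl2, rt, filter; then Rh2(PTAD)4 (1 mol %) of the handedness that delivers (2'R,3'S)-40, CH2Cl2, 0 °C
Reagents that add atoms: none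
Why: MnO2 dehydrogenates the hydrazone to the diaryldiazomethane, and the chiral dirhodium catalyst turns it into a donor/donor carbene that inserts into the OCH2 of the DMB ether (enantioselective intramolecular 1,5 C–H insertion); this closes furan ring 2 cis with C3' set as S by the catalyst.

Step 27
Reactants: 40 cis nona-ether
Product: 41 trans nona-ether (2R,3R,αR,2'S,3'S)
Conditions: CF3CO2H (2 equiv), CH2Cl2, 0 °C
Reagents that add atoms: none
Why: Acid-catalysed epimerisation: reversible heterolysis of C2'–O gives a cation stabilised by the ortho- and para-methoxy groups, and reclosure gives the more stable trans ring (2'S) with C3' untouched; the C2–O bond of furan ring 1 ionises less readily and that ring is already trans.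

Step 28
Reactants: 41 trans nona-ether
Product: 42 CNP0283541.1 (2R,3R,αR,2'S,3'S nonaphenol)
Conditions: BBr3 (30 equiv), CH2Cl2, −78 °C to rt; then H2O
Reagents that add atoms: none
Why: Lewis-acid dealkylation of all nine aryl alkyl ethers (eight methyl, one ethyl) through aryloxyboranes and bromide attack on the alkyl groups, then hydrolysis; no stereocentre is involved.

**Compound list**

1 | 3,5-dihydroxybenzyl alcohol | OCc1cc(O)cc(O)c1 | starting material
2 | 4-methoxybenzyl chloride | COc1ccc(CCl)cc1 | starting material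
3 | [3,5-bis(4-methoxybenzyloxy)phenyl]methanol | OCc1cc(OCc2ccc(OC)cc2)cc(OCc2ccc(OC)cc2)c1 | intermediate
4 | tert-butyl{[3,5-bis(4-methoxybenzyloxy)benzyl]oxy}dimethylsilane | CC(C)(C)[Si](C)(C)OCc1cc(OCc2ccc(OC)cc2)cc(OCc2ccc(OC)cc2)c1 | intermediate
5 | {[2-bromo-3,5-bis(4-methoxybenzyloxy)benzyl]oxy}(tert-butyl)dimethylsilane | CC(C)(C)[Si](C)(C)OCc1cc(OCc2ccc(OC)cc2)cc(OCc2ccc(OC)cc2)c1Br | intermediate
6 | methyl 2-[2-(tert-butyldimethylsilyloxymethyl)-4,6-bis(4-methoxybenzyloxy)phenyl]acetate | COC(=O)Cc1c(CO[Si](C)(C)C(C)(C)C)cc(OCc2ccc(OC)cc2)cc1OCc1ccc(OC)cc1 | intermediate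
7 | methyl 2-diazo-2-[2-(tert-butyldimethylsilyloxymethyl)-4,6-bis(4-methoxybenzyloxy)phenyl]acetate | COC(=O)C(=[N+]=[N-])c1c(CO[Si](C)(C)C(C)(C)C)cc(OCc2ccc(OC)cc2)cc1OCc1ccc(OC)cc1 | intermediate
8 | methyl (2R,3S)-4-(tert-butyldimethylsilyloxymethyl)-6-(4-methoxybenzyloxy)-2-(4-methoxyphenyl)-2,3-dihydrobenzofuran-3-carboxylate (cis ester) | COc1ccc([C@@H]2Oc3cc(OCc4ccc(OC)cc4)cc(CO[Si](C)(C)C(C)(C)C)c3[C@@H]2C(=O)OC)cc1 | intermediate
9 | methyl (2R,3R)-4-(tert-butyldimethylsilyloxymethyl)-6-(4-methoxybenzyloxy)-2-(4-methoxyphenyl)-2,3-dihydrobenzofuran-3-carboxylate (trans ester) | COc1ccc([C@@H]2Oc3cc(OCc4ccc(OC)cc4)cc(CO[Si](C)(C)C(C)(C)C)c3[C@H]2C(=O)OC)cc1 | intermediate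
10 | (2R,3R)-4-(tert-butyldimethylsilyloxymethyl)-6-(4-methoxybenzyloxy)-2-(4-methoxyphenyl)-2,3-dihydrobenzofuran-3-carbaldehyde | COc1ccc([C@@H]2Oc3cc(OCc4ccc(OC)cc4)cc(CO[Si](C)(C)C(C)(C)C)c3[C@H]2C=O)cc1 | intermediate
11 | (2R,3R)-4-(tert-butyldimethylsilyloxymethyl)-3-(2,2-dibromovinyl)-6-(4-methoxybenzyloxy)-2-(4-methoxyphenyl)-2,3-dihydrobenzofuran | COc1ccc([C@@H]2Oc3cc(OCc4ccc(OC)cc4)cc(CO[Si](C)(C)C(C)(C)C)c3[C@H]2C=C(Br)Br)cc1 | intermediate
12 | [(2R,3R)-3-(2,2-dibromovinyl)-6-(4-methoxybenzyloxy)-2-(4-methoxyphenyl)-2,3-dihydrobenzofuran-4-yl]methanol | COc1ccc([C@@H]2Oc3cc(OCc4ccc(OC)cc4)cc(CO)c3[C@H]2C=C(Br)Br)cc1 | intermediate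
13 | (2R,3R)-4-(bromomethyl)-3-(2,2-dibromovinyl)-6-(4-methoxybenzyloxy)-2-(4-methoxyphenyl)-2,3-dihydrobenzofuran | COc1ccc([C@@H]2Oc3cc(OCc4ccc(OC)cc4)cc(CBr)c3[C@H]2C=C(Br)Br)cc1 | intermediate
14 | (R)-4-benzyl-2-oxazolidinone | O=C1N[C@H](Cc2ccccc2)CO1 | starting material
15 | (2,4-dimethoxyphenyl)acetic acid | COc1ccc(CC(=O)O)c(OC)c1 | starting material
16 | (2,4-dimethoxyphenyl)acetic pivalic anhydride (not isolated) | COc1ccc(CC(=O)OC(=O)C(C)(C)C)c(OC)c1 | intermediate
17 | (R)-4-benzyl-3-[(2,4-dimethoxyphenyl)acetyl]oxazolidin-2-one | COc1ccc(CC(=O)N2[C@H](Cc3ccccc3)COC2=O)c(OC)c1 | intermediate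
18 | (R)-4-benzyl-3-[(2R)-3-[(2R,3R)-3-(2,2-dibromovinyl)-6-(4-methoxybenzyloxy)-2-(4-methoxyphenyl)-2,3-dihydrobenzofuran-4-yl]-2-(2,4-dimethoxyphenyl)propanoyl]oxazolidin-2-one | COc1ccc([C@@H]2Oc3cc(OCc4ccc(OC)cc4)cc(C[C@@H](C(=O)N4[C@H](Cc5ccccc5)COC4=O)c4ccc(OC)cc4OC)c3[C@H]2C=C(Br)Br)cc1 | intermediate
19 | (2R)-3-[(2R,3R)-3-(2,2-dibromovinyl)-6-(4-methoxybenzyloxy)-2-(4-methoxyphenyl)-2,3-dihydrobenzofuran-4-yl]-2-(2,4-dimethoxyphenyl)propan-1-ol | COc1ccc([C@@H]2Oc3cc(OCc4ccc(OC)cc4)cc(C[C@@H](CO)c4ccc(OC)cc4OC)c3[C@H]2C=C(Br)Br)cc1 | intermediate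
20 | (2R)-3-[(2R,3R)-3-(2,2-dibromovinyl)-6-(4-methoxybenzyloxy)-2-(4-methoxyphenyl)-2,3-dihydrobenzofuran-4-yl]-2-(2,4-dimethoxyphenyl)propanal | COc1ccc([C@@H]2Oc3cc(OCc4ccc(OC)cc4)cc(C[C@@H](C=O)c4ccc(OC)cc4OC)c3[C@H]2C=C(Br)Br)cc1 | intermediate
21 | (2R,3R)-3-(2,2-dibromovinyl)-4-[(2S)-2-(2,4-dimethoxyphenyl)but-3-yn-1-yl]-6-(4-methoxybenzyloxy)-2-(4-methoxyphenyl)-2,3-dihydrobenzofuran | COc1ccc([C@@H]2Oc3cc(OCc4ccc(OC)cc4)cc(C[C@@H](C#C)c4ccc(OC)cc4OC)c3[C@H]2C=C(Br)Br)cc1 | intermediate
22 | lithium acetylide of 21 (not isolated) | COc1ccc([C@@H]2Oc3cc(OCc4ccc(OC)cc4)cc(C[C@@H](C#C[Li])c4ccc(OC)cc4OC)c3[C@H]2C=C(Br)Br)cc1 | intermediate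
23 | lithium ynolate from 22 (not isolated) | COc1ccc([C@@H]2Oc3cc(OCc4ccc(OC)cc4)cc(C[C@@H](C#CO[Li])c4ccc(OC)cc4OC)c3[C@H]2C=C(Br)Br)cc1 | intermediate
24 | (2R,3R)-3-(2,2-dibromovinyl)-4-[(2S)-2-(2,4-dimethoxyphenyl)-4-(triisopropylsilyloxy)but-3-yn-1-yl]-6-(4-methoxybenzyloxy)-2-(4-methoxyphenyl)-2,3-dihydrobenzofuran | COc1ccc([C@@H]2Oc3cc(OCc4ccc(OC)cc4)cc(C[C@@H](C#CO[Si](C(C)C)(C(C)C)C(C)C)c4ccc(OC)cc4OC)c3[C@H]2C=C(Br)Br)cc1 | intermediate
25 | C3 lithium acetylide of 26 (not isolated) | COc1ccc([C@@H]2Oc3cc(OCc4ccc(OC)cc4)cc(C[C@@H](C#CO[Si](C(C)C)(C(C)C)C(C)C)c4ccc(OC)cc4OC)c3[C@H]2C#C[Li])cc1 | intermediate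
26 | (2R,3R)-3-ethynyl-4-[(2S)-2-(2,4-dimethoxyphenyl)-4-(triisopropylsilyloxy)but-3-yn-1-yl]-6-(4-methoxybenzyloxy)-2-(4-methoxyphenyl)-2,3-dihydrobenzofuran (key-step precursor) | COc1ccc([C@@H]2Oc3cc(OCc4ccc(OC)cc4)cc(C[C@@H](C#CO[Si](C(C)C)(C(C)C)C(C)C)c4ccc(OC)cc4OC)c3[C@H]2C#C)cc1 | intermediate
27 | ethoxyacetylene | C#COCC | starting material
28 | tetracyclic ring-B silyl ether (2R,3R,αR; Cb3-OEt, Cb5-OSi(i-Pr)3, C6-OPMB; key-step product) | COc1ccc([C@@H]2Oc3cc(OCc5ccc(OC)cc5)cc4c3[C@H]2c2cc(OCC)cc(O[Si](C(C)C)(C(C)C)C(C)C)c2[C@@H](c2ccc(OC)cc2OC)C4)cc1 | intermediate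
29 | tetrabutylammonium ring-B phenoxide from 28 (not isolated) | COc1ccc([C@@H]2Oc3cc(OCc5ccc(OC)cc5)cc4c3[C@H]2c2cc(OCC)cc([O-])c2[C@@H](c2ccc(OC)cc2OC)C4)cc1.CCCC[N+](CCCC)(CCCC)CCCC | intermediate
30 | tetracyclic ring-B methyl ether (2R,3R,αR; Cb3-OEt, Cb5-OMe, C6-OPMB) | COc1ccc([C@@H]2Oc3cc(OCc5ccc(OC)cc5)cc4c3[C@H]2c2cc(OCC)cc(OC)c2[C@@H](c2ccc(OC)cc2OC)C4)cc1 | intermediate
31 | tetracyclic central phenol (2R,3R,αR; C6-OH) | COc1ccc([C@@H]2Oc3cc(O)cc4c3[C@H]2c2cc(OCC)cc(OC)c2[C@@H](c2ccc(OC)cc2OC)C4)cc1 | intermediate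
32 | tetracyclic salicylaldehyde (2R,3R,αR; C6-OH, C5-CHO) | COc1ccc([C@@H]2Oc3cc(O)c(C=O)c4c3[C@H]2c2cc(OCC)cc(OC)c2[C@@H](c2ccc(OC)cc2OC)C4)cc1 | intermediate
33 | 2,4-dimethoxybenzyl alcohol | COc1ccc(CO)c(OC)c1 | starting material
34 | tetracyclic DMB ether aldehyde (2R,3R,αR; C6-ODMB, C5-CHO) | COc1ccc([C@@H]2Oc3cc(OCc5ccc(OC)cc5OC)c(C=O)c4c3[C@H]2c2cc(OCC)cc(OC)c2[C@@H](c2ccc(OC)cc2OC)C4)cc1 | intermediate
35 | 3,5-dimethoxyphenylmagnesium bromide | COc1cc(OC)cc([Mg]Br)c1 | starting material
36 | tetracyclic diaryl carbinol (2R,3R,αR; carbinol epimers) | COc1ccc([C@@H]2Oc3cc(OCc5ccc(OC)cc5OC)c(C(O)c5cc(OC)cc(OC)c5)c4c3[C@H]2c2cc(OCC)cc(OC)c2[C@@H](c2ccc(OC)cc2OC)C4)cc1 | intermediate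
37 | tetracyclic diaryl ketone (2R,3R,αR) | COc1ccc([C@@H]2Oc3cc(OCc5ccc(OC)cc5OC)c(C(=O)c5cc(OC)cc(OC)c5)c4c3[C@H]2c2cc(OCC)cc(OC)c2[C@@H](c2ccc(OC)cc2OC)C4)cc1 | intermediate
38 | tetracyclic diaryl ketone hydrazone (2R,3R,αR) | COc1ccc([C@@H]2Oc3cc(OCc5ccc(OC)cc5OC)c(C(=NN)c5cc(OC)cc(OC)c5)c4c3[C@H]2c2cc(OCC)cc(OC)c2[C@@H](c2ccc(OC)cc2OC)C4)cc1 | intermediate
39 | tetracyclic diaryldiazomethane (2R,3R,αR; not isolated) | COc1ccc([C@@H]2Oc3cc(OCc5ccc(OC)cc5OC)c(C(=[N+]=[N-])c5cc(OC)cc(OC)c5)c4c3[C@H]2c2cc(OCC)cc(OC)c2[C@@H](c2ccc(OC)cc2OC)C4)cc1 | intermediate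
40 | cis nona-ether (2R,3R,αR,2'R,3'S) | COc1ccc([C@@H]2Oc3cc4c(c5c3[C@H]2c2cc(OCC)cc(OC)c2[C@@H](c2ccc(OC)cc2OC)C5)[C@H](c2cc(OC)cc(OC)c2)[C@H](c2ccc(OC)cc2OC)O4)cc1 | intermediate
41 | trans nona-ether (2R,3R,αR,2'S,3'S) | COc1ccc([C@@H]2Oc3cc4c(c5c3[C@H]2c2cc(OCC)cc(OC)c2[C@@H](c2ccc(OC)cc2OC)C5)[C@H](c2cc(OC)cc(OC)c2)[C@@H](c2ccc(OC)cc2OC)O4)cc1 | intermediate
42 | CNP0283541.1 | Oc1ccc([C@@H]2Oc3cc4c(c5c3[C@H]2c2cc(O)cc(O)c2[C@@H](c2ccc(O)cc2O)C5)[C@H](c2cc(O)cc(O)c2)[C@@H](c2ccc(O)cc2O)O4)cc1 | target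

**Step count**

Total step count: 28. Longest linear sequence: 27 steps (steps 1–10 and 12–28; step 11 is the side branch).

**Steps most likely to fail**

Step 18 (cyclotrimerisation). The oxidative coupling across the five-atom tether may be slower than oligomerisation of ethoxyacetylene on the cationic metal. The monoalkyne may also couple first with only one alkyne of 26, which would give open or regioisomeric arenes. The Lewis-acidic metal may in addition degrade the silyl ynol ether. The fallback sets out from 26 and returns at 28. The monoalkyne is replaced by ketene diethyl acetal (1,1-diethoxyethene), an alkene that cannot trimerise and whose gem-diethoxy carbon is strongly biased towards the CH terminus. The same rhodium-catalysed diyne cyclisation with this alkene (diyne–ene cyclotrimerisation with an enol-ether-type alkyne surrogate) should give the ring-B diethoxycyclohexadiene F1, which should aromatise by loss of ethanol under the reaction conditions to 28.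

Step 26 (carbene insertion for furan ring 2). The hydrazone may form slowly at the doubly ortho-substituted ketone. The hindered donor/donor carbene may dimerise to the azine or insert with poor facial selectivity, so that furan ring 2 forms in low yield or as a mixture. The fallback sets out from ketone 37 and returns at 41. Corey–Chaykovsky methylenation (Me3S+ I−, KOt-Bu, DMSO/THF) should give the 2,2-diaryl oxirane F2. ZnI2-catalysed Meinwald rearrangement should give the diarylacetaldehyde F3. Addition of 2,4-dimethoxyphenylmagnesium bromide should give the secondary alcohol F4. CF3CO2H in CH2Cl2 should then remove the DMB ether to give the phenol F5 (not isolated) and ionise the doubly activated benzylic alcohol, so that the phenol captures the cation and closes the trans dihydrofuran. C3' is not controlled on this path, so 41 should form together with its (2'R,3'R) trans diastereomer F6. The two are diastereomers because of the three fixed stereocentres, and would be separated by chromatography.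

Step 28 (global dealkylation). The Lewis acid may ionise the benzylic C2'–O and C2–O bonds of the two dihydrofurans, so that ring opening, bromide capture or Friedel–Crafts recombination competes with ether cleavage. The ethyl ether may also be cleaved incompletely. The fallback sets out from 41 and returns at 42. It uses nucleophilic instead of electrophilic dealkylation: sodium ethanethiolate in DMF at 140 °C attacks the alkyl carbons by SN2 under basic conditions in which no benzylic cation can form. The ethyl ether needs the longest time.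

**Further compounds**

F1 | step 18 | ring-B diethoxycyclohexadiene (2R,3R,αR; Cb3(OEt)2, Cb4H2, diene Cb2=Cb1–Cb6=Cb5, Cb5-OSi(i-Pr)3) | COc1ccc([C@@H]2Oc3cc(OCc6ccc(OC)cc6)cc4c3[C@H]2C5=CC(OCC)(OCC)CC(O[Si](C(C)C)(C(C)C)C(C)C)=C5[C@@H](c5ccc(OC)cc5OC)C4)cc1
F2 | step 26 | 2,2-diaryl oxirane from ketone 37 (2R,3R,αR; epimers at the oxirane carbon) | COc1ccc([C@@H]2Oc3cc(OCc5ccc(OC)cc5OC)c(C5(CO5)c5cc(OC)cc(OC)c5)c4c3[C@H]2c2cc(OCC)cc(OC)c2[C@@H](c2ccc(OC)cc2OC)C4)cc1
F3 | step 26 | diarylacetaldehyde (2R,3R,αR; epimers at the new methine) | COc1ccc([C@@H]2Oc3cc(OCc5ccc(OC)cc5OC)c(C(C=O)c5cc(OC)cc(OC)c5)c4c3[C@H]2c2cc(OCC)cc(OC)c2[C@@H](c2ccc(OC)cc2OC)C4)cc1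
F4 | step 26 | secondary alcohol from F3 and 2,4-dimethoxyphenylmagnesium bromide (2R,3R,αR; mixture at the two new centres) | COc1ccc([C@@H]2Oc3cc(OCc5ccc(OC)cc5OC)c(C(C(O)c5ccc(OC)cc5OC)c5cc(OC)cc(OC)c5)c4c3[C@H]2c2cc(OCC)cc(OC)c2[C@@H](c2ccc(OC)cc2OC)C4)cc1
F5 | step 26 | phenol from F4 after loss of the DMB group (not isolated) | COc1ccc([C@@H]2Oc3cc(O)c(C(C(O)c5ccc(OC)cc5OC)c5cc(OC)cc(OC)c5)c4c3[C@H]2c2cc(OCC)cc(OC)c2[C@@H](c2ccc(OC)cc2OC)C4)cc1
F6 | step 26 | trans nona-ether diastereomer (2R,3R,αR,2'R,3'R) | COc1ccc([C@@H]2Oc3cc4c(c5c3[C@H]2c2cc(OCC)cc(OC)c2[C@@H](c2ccc(OC)cc2OC)C5)[C@@H](c2cc(OC)cc(OC)c2)[C@H](c2ccc(OC)cc2OC)O4)cc1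
F0 | step 28 | none | none
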